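You want to know how the opening rate of this coupling moves with c coupling partner and c starting material, and how much target the alpha flask holds at 30 min.

| flask | starting material | coupling partner | time |
|---|---|---|---|
| epsilon | 0.120 M | 0.360 M |  |
| zeta | 0.0600 M | 0.300 M |  |
| theta | 0.180 M | 0.360 M |  |
| beta | 0.120 M | 0.720 M |  |
| alpha | 0.120 M | 0.360 M | 30 min |

- epsilon run (time / min: [target] / M): 1.7: 0.0169; 3.4: 0.0281; 5.1: 0.0356; 6.9: 0.0417; 8.6: 0.0452; 10: 0.0476; 12: 0.0496
- zeta run (time / min: [target] / M): 1.7: 0.0064; 3.4: 0.0104; 5.1: 0.0140; 6.9: 0.0166; 8.6: 0.0186; 10: 0.0200; 12: 0.0209
- theta run (time / min: [target] / M): 1.7: 0.0248; 3.4: 0.0410; 5.1: 0.0515; 6.9: 0.0593; 8.6: 0.0641; 10: 0.0670; 12: 0.0695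
- beta run (time / min: [target] / M): 1.7: 0.0534; 3.4: 0.0760; 5.1: 0.0847; 6.9: 0.0896; 8.6: 0.0898; 10: 0.0902; 12: 0.0885

(readings scatter by 4 × 10⁻⁴ M)

- how the opening rate goes with [coupling partner] round the charge of the epsilon run: the exponent of the rate at two percent of starting material gone to target
- how the opening rate goes with [starting material] round the charge of the epsilon run: the exponent of the rate at two percent of starting material gone to target (one fixed amount of target, the same in the runs compared)
- target in the alpha run at 30 min, as a share of the starting material charged

- Overall: starting material + coupling partner -> target.
- Constant volume, constant temperature.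
- "The second partner" is coupling partner.
- An order is taken over about fifteen percent of the charge, up and down.

Turn the first question round and ask what the readings would show if the coupling partner entered the rate once, as a first-order reactant. The epsilon and beta flasks hold the same c starting material, and beta holds twice the c coupling partner, so beta's rate would then be twice epsilon's. To reckon opening rates of my own, note that in the epsilon, beta and theta flasks the second reading comes at twice the time of the first. The gain over the second interval divided by the gain over the first is then the factor by which a curve closing exponentially shrinks per interval, its logarithm gives the rate constant, and the opening rate follows. Taking the curve as exponential over those two intervals, epsilon gives 0.0121 M/min and beta gives 0.0468 M/min, a ratio of 3.86, which stands a factor 1.93 beyond the first-order case.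

The partner exponent, 1.95, is the logarithm of that rate ratio over the logarithm of the charge ratio; it is an apparent reaction order, and it is the number I commit to. Read the other way, epsilon at half of beta's partner carries a quarter of beta's opening rate. For starting material, the theta flask holds 1.50 times epsilon's charge, and the same reckoning gives it 0.0179 M/min, a rate ratio of 1.48 and so an exponent of 0.962.

The forecast gives 1.95 for the partner, between 1.7 and 2.15, and 1 for starting material, between 0.85 and 1.15. For alpha, whose charge repeats epsilon's, it says “it sits at the plateau” and gives 43.5 %, between 40 % and 45.5 %.

    starting material + 2 coupling partner → target + coupling partner (0.7860 /M²/min)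
    coupling partner → lost reagent (0.02976 /min)
    target → decomposed product (0.02604 /min)

The flask gives 2.0 in the partner, 1.0 in starting material, and 36.2 % in the alpha flask at 30 min, which is 7.3 percentage points under the forecast. That share is 0.0434 M of target, less than the 0.0496 M that the epsilon flask, with the same charge, showed at 12 min. Now put the partner exponent to the zeta flask: epsilon's rate, times the starting-material ratio 0.500, times the partner ratio 0.833 raised to 1.95, gives 0.00407 M/min, and the zeta flask reads 0.0038 M/min.

(The runs were generated by integration on assumed constants; the scatter is artificial.)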